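**Retrosynthetic overview**
- Target ⇒ acrylic acid + aryl bromide (Heck at C5), then ⇒ p-coumaric acid + (2S)-2-[(2S)-5-bromo-2,3-dihydrobenzofuran-2-yl]propan-1-ol (Mitsunobu ester C–O), the alcohol carried as its silyl ether.
- Key disconnection: the benzene ring and the dihydrofuran ring of the bromodihydrobenzofuran are opened together (retro intramolecular alkyne/1,2-diazine Diels–Alder with N2 loss) ⇒ 3-bromo-6-(homopropargyloxy)pyridazine.
- ⇒ 3,6-dibromopyridazine + syn-(2S,3S)-homopropargylic alcohol (SNAr).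
- ⇒ allenylboronate + O-silylated (S)-Roche aldehyde (catalyst-controlled propargylation) ⇐ (S)-Roche ester.
- Ring order: the p-hydroxyphenyl ring is bought; the pyridazine is bought and sacrificed; the arene and dihydrofuran rings form together in step 5.

Assumption: (S)-Roche ester, 3,6-dibromopyridazine, allenylboronic acid pinacol ester and (S)-TRIP are taken as catalogue items, and (S)-TRIP is taken to add to the aldehyde Si face (mirror of the Re-face sense of the (R)-catalyst), which is recalled rather than re-derived.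

**Step 1**
Reactants: 1 methyl (2S)-3-hydroxy-2-methylpropanoate; 2 tert-butyl(chloro)diphenylsilane
Product: 3 methyl (2S)-3-[(tert-butyldiphenylsilyl)oxy]-2-methylpropanoate
Conditions: TBDPSCl, imidazole, DMF, 0 °C → rt
Reagents that add atoms: tert-butyl(chloro)diphenylsilane (2), CC(C)(C)[Si](Cl)(c1ccccc1)c1ccccc1
Why: Imidazole-promoted O-silylation of the primary alcohol; the bulky TBDPS group is chosen because it resists 1,3 O→O migration in the later alkoxide step, and the stereocentre is not touched.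

**Step 2**
Reactants: 3 methyl (2S)-3-[(tert-butyldiphenylsilyl)oxy]-2-methylpropanoate
Product: 5 (2S)-3-[(tert-butyldiphenylsilyl)oxy]-2-methylpropanal, via diisobutylaluminium hemiacetal 4 (not isolated)
Conditions: DIBAL-H (1.1 equiv), CH2Cl2, −78 °C; MeOH, then aq. Rochelle salt; used crude
Reagents that add atoms: none
Why: Partial ester reduction with DIBAL-H, where the tetrahedral aluminium hemiacetal is stable at −78 °C and releases the aldehyde only on work-up; the α-stereocentre is kept by cold, non-basic handling.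

**Step 3**
Reactants: 5 (2S)-3-[(tert-butyldiphenylsilyl)oxy]-2-methylpropanal; 6 allenylboronic acid pinacol ester
Product: 8 (2S,3S)-1-[(tert-butyldiphenylsilyl)oxy]-2-methylhex-5-yn-3-ol, via pinacol borate ester 7 (not isolated)
Conditions: (S)-TRIP (10 mol %), 4 Å MS, toluene, −20 °C; aq. NaHCO3 work-up
Reagents that add atoms: allenylboronic acid pinacol ester (6), C=C=CB1OC(C)(C)C(C)(C)O1
Why: Chiral phosphoric acid-catalysed asymmetric propargylation (SE2′ allenylboration through a closed six-membered transition state), in which the (S)-catalyst directs the propargyl group to the Si face of the aldehyde and so sets the (3S) carbinol (the future ring C2, 2,3-syn to the methyl group and also the Felkin sense), while the methyl stereocentre comes unchanged from the Roche ester.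

**Step 4**
Reactants: 8 (2S,3S)-1-[(tert-butyldiphenylsilyl)oxy]-2-methylhex-5-yn-3-ol; 9 3,6-dibromopyridazine
Product: 11 3-bromo-6-{[(2S,3S)-1-[(tert-butyldiphenylsilyl)oxy]-2-methylhex-5-yn-3-yl]oxy}pyridazine, via sodium alkoxide 10 (not isolated)
Conditions: NaH (1.1 equiv), 9 (1.2 equiv) present from the start, THF, 0 °C → rt
Reagents that add atoms: 3,6-dibromopyridazine (9), Brc1ccc(Br)nn1
Why: SNAr (addition–elimination) of the secondary alkoxide on the electron-poor 1,2-diazine, which stops at mono-substitution because the alkoxy group deactivates the ring, and which keeps the carbinol configuration because only the O–aryl bond is formed.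

**Step 5**
Reactants: 11 3-bromo-6-{[(2S,3S)-1-[(tert-butyldiphenylsilyl)oxy]-2-methylhex-5-yn-3-yl]oxy}pyridazine
Product: 13 tert-butyl{(2S)-2-[(2S)-5-bromo-2,3-dihydro-1-benzofuran-2-yl]propoxy}diphenylsilane, via diazabicyclooctatriene cycloadduct 12 (not isolated)
Conditions: 1,3,5-triisopropylbenzene (0.02 M), BHT (cat.), 230 °C, Ar, sealed tube, 12–24 h
Reagents that add atoms: none
Why: Intramolecular inverse-electron-demand Diels–Alder of the tethered alkyne across C3/C6 of the pyridazine followed by retro-Diels–Alder loss of N2 builds the benzene and dihydrofuran rings in one operation, the three-atom tether forcing Br para to the ring oxygen (C5) and both stereocentres being untouched spectators; the reaction type is known for alkyne-tethered 1,2-diazines, and this weakly activated bromo/alkoxy case sits at its demanding end.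

**Step 6**
Reactants: 13 tert-butyl{(2S)-2-[(2S)-5-bromo-2,3-dihydro-1-benzofuran-2-yl]propoxy}diphenylsilane
Product: 14 (2S)-2-[(2S)-5-bromo-2,3-dihydro-1-benzofuran-2-yl]propan-1-ol
Conditions: HF·pyridine, THF/pyridine, 0 °C → rt
Reagents that add atoms: none
Why: Fluoride-driven Si–O cleavage (silyl ether deprotection) that leaves the aryl bromide, the aryl alkyl ether and both stereocentres alone.

**Step 7**
Reactants: 14 (2S)-2-[(2S)-5-bromo-2,3-dihydro-1-benzofuran-2-yl]propan-1-ol; 15 (E)-4-hydroxycinnamic acid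
Product: 17 (2S)-2-[(2S)-5-bromo-2,3-dihydro-1-benzofuran-2-yl]propyl (2E)-3-(4-hydroxyphenyl)prop-2-enoate, via alkoxyphosphonium coumarate 16 (not isolated)
Conditions: PPh3 (1.3 equiv), DIAD (1.3 equiv), 15 (1.3 equiv), THF, 0 °C → rt
Reagents that add atoms: (E)-4-hydroxycinnamic acid (15), OC(=O)/C=C/c1ccc(O)cc1
Why: Mitsunobu esterification in which only the carboxylic acid (pKa about 4.6) is acidic enough to protonate the betaine and its carboxylate displaces the primary alkoxyphosphonium, so the phenol (pKa about 10) needs no protection and no stereocentre is involved (SN2 at CH2).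

**Step 8**
Reactants: 17 (2S)-2-[(2S)-5-bromo-2,3-dihydro-1-benzofuran-2-yl]propyl (2E)-3-(4-hydroxyphenyl)prop-2-enoate; 18 acrylic acid
Product: 19 (2E)-3-[(2S)-2-{(2S)-1-[(2E)-3-(4-hydroxyphenyl)prop-2-enoyl]oxypropan-2-yl}-2,3-dihydro-1-benzofuran-5-yl]prop-2-enoic acid
Conditions: Pd(OAc)2 (5 mol %), P(o-tol)3 (12 mol %), acrylic acid (3 equiv), Et3N (4 equiv), DMF, 100 °C; 1 M HCl work-up
Reagents that add atoms: acrylic acid (18), C=CC(=O)O
Why: Mizoroki–Heck reaction (oxidative addition into Ar–Br, syn-carbopalladation at the unsubstituted acrylate terminus, syn-β-hydride elimination) gives the E-cinnamic acid directly, the 1,2-disubstituted coumarate alkene being far less reactive than excess acrylic acid and the stereocentres being remote.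

**Compound list**
1 | methyl (2S)-3-hydroxy-2-methylpropanoate ((S)-Roche ester) | C[C@@H](CO)C(=O)OC | starting material
2 | tert-butyl(chloro)diphenylsilane | CC(C)(C)[Si](Cl)(c1ccccc1)c1ccccc1 | starting material
3 | methyl (2S)-3-[(tert-butyldiphenylsilyl)oxy]-2-methylpropanoate | C[C@@H](CO[Si](c1ccccc1)(c1ccccc1)C(C)(C)C)C(=O)OC | intermediate
4 | {(2S)-3-[(tert-butyldiphenylsilyl)oxy]-1-methoxy-2-methylpropoxy}bis(2-methylpropyl)alumane (aluminium hemiacetal, acetal carbon unassigned) | C[C@@H](CO[Si](c1ccccc1)(c1ccccc1)C(C)(C)C)C(OC)O[Al](CC(C)C)CC(C)C | intermediate (not isolated)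
5 | (2S)-3-[(tert-butyldiphenylsilyl)oxy]-2-methylpropanal | C[C@@H](CO[Si](c1ccccc1)(c1ccccc1)C(C)(C)C)C=O | intermediate
6 | allenylboronic acid pinacol ester (4,4,5,5-tetramethyl-2-(propa-1,2-dien-1-yl)-1,3,2-dioxaborolane) | C=C=CB1OC(C)(C)C(C)(C)O1 | starting material
7 | 2-{[(2S,3S)-1-[(tert-butyldiphenylsilyl)oxy]-2-methylhex-5-yn-3-yl]oxy}-4,4,5,5-tetramethyl-1,3,2-dioxaborolane | C[C@@H](CO[Si](c1ccccc1)(c1ccccc1)C(C)(C)C)[C@@H](OB1OC(C)(C)C(C)(C)O1)CC#C | intermediate (not isolated)
8 | (2S,3S)-1-[(tert-butyldiphenylsilyl)oxy]-2-methylhex-5-yn-3-ol (2,3-syn) | C[C@@H](CO[Si](c1ccccc1)(c1ccccc1)C(C)(C)C)[C@@H](O)CC#C | intermediate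
9 | 3,6-dibromopyridazine | Brc1ccc(Br)nn1 | starting material
10 | sodium (2S,3S)-1-[(tert-butyldiphenylsilyl)oxy]-2-methylhex-5-yn-3-olate | C[C@@H](CO[Si](c1ccccc1)(c1ccccc1)C(C)(C)C)[C@@H]([O-])CC#C.[Na+] | intermediate (not isolated)
11 | 3-bromo-6-{[(2S,3S)-1-[(tert-butyldiphenylsilyl)oxy]-2-methylhex-5-yn-3-yl]oxy}pyridazine | C[C@@H](CO[Si](c1ccccc1)(c1ccccc1)C(C)(C)C)[C@@H](Oc1ccc(Br)nn1)CC#C | intermediate
12 | oxolane-fused 1-bromo-2,3-diazabicyclo[2.2.2]octa-2,5,7-triene cycloadduct (ring O on the C4 bridgehead, ring CH2 on alkene C5; bridgeheads formed as a mixture of both facial isomers, side-chain centres S,S) | C[C@@H](CO[Si](c1ccccc1)(c1ccccc1)C(C)(C)C)[C@@H]1CC2=CC3(Br)C=CC2(O1)N=N3 | intermediate (not isolated)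
13 | tert-butyl{(2S)-2-[(2S)-5-bromo-2,3-dihydro-1-benzofuran-2-yl]propoxy}diphenylsilane | C[C@@H](CO[Si](c1ccccc1)(c1ccccc1)C(C)(C)C)[C@@H]1Cc2cc(Br)ccc2O1 | intermediate
14 | (2S)-2-[(2S)-5-bromo-2,3-dihydro-1-benzofuran-2-yl]propan-1-ol | C[C@@H](CO)[C@@H]1Cc2cc(Br)ccc2O1 | intermediate
15 | (E)-4-hydroxycinnamic acid (p-coumaric acid) | OC(=O)/C=C/c1ccc(O)cc1 | starting material
16 | {(2S)-2-[(2S)-5-bromo-2,3-dihydro-1-benzofuran-2-yl]propoxy}triphenylphosphonium (E)-4-hydroxycinnamate | C[C@@H](CO[P+](c1ccccc1)(c1ccccc1)c1ccccc1)[C@@H]1Cc2cc(Br)ccc2O1.[O-]C(=O)/C=C/c1ccc(O)cc1 | intermediate (not isolated)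
17 | (2S)-2-[(2S)-5-bromo-2,3-dihydro-1-benzofuran-2-yl]propyl (2E)-3-(4-hydroxyphenyl)prop-2-enoate | C[C@@H](COC(=O)/C=C/c1ccc(O)cc1)[C@@H]1Cc2cc(Br)ccc2O1 | intermediate
18 | acrylic acid | C=CC(=O)O | starting material
19 | (2E)-3-[(2S)-2-{(2S)-1-[(2E)-3-(4-hydroxyphenyl)prop-2-enoyl]oxypropan-2-yl}-2,3-dihydro-1-benzofuran-5-yl]prop-2-enoic acid (CNP0224846.1) | C[C@@H](COC(=O)/C=C/c1ccc(O)cc1)[C@@H]1Cc2cc(/C=C/C(=O)O)ccc2O1 | target

**Totals**
Total step count: 8. Longest linear sequence: 8 (fully linear from 1).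

**Steps most likely to fail**

Step 5 (key cycloaddition). The alkyne is unactivated and the diazine carries a donor alkoxy group, so 230 °C may instead cause thermal loss of the side chain (pyridazinone formation) or decomposition. The fallback sets out from 8 and comes back at 13. Alcohol 8 is treated with KH and trichloroethylene in THF to give the (E)-1,2-dichlorovinyl ether F3. n-BuLi (3.3 equiv, −78 °C, then MeOH) converts this into the ethynyl ether diyne F4. A RhCl(PPh3)3-catalysed [2+2+2] cyclotrimerisation of F4 with acetylene (1 atm, toluene, rt) again closes the arene and the dihydrofuran together, with no regiochemical question, and gives the unbrominated dihydrobenzofuran F5. NBS in MeCN at 0 °C then brominates para to the ring oxygen to give 13.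

Step 3 (catalyst-controlled propargylation). The diastereoselectivity on this α-chiral aldehyde, and the sense of the catalyst, could fall short. The fallback sets out from 5 and comes back at 8. Aldehyde 5 is propargylated without a chiral catalyst (propargyl bromide, Zn, THF/aq. NH4Cl), and the syn alcohol 8 is separated by chromatography from its epimer, the (2S,3R) anti alcohol F1. F1 is recycled by Mitsunobu inversion (4-nitrobenzoic acid, PPh3, DIAD) to the (3S) 4-nitrobenzoate F2, and methanolysis (K2CO3, MeOH) gives 8.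

Step 8 (Heck with free acid and free phenol). Catalyst poisoning or sluggish coupling of the electron-rich bromide is possible. The fallback sets out from 17 and comes back at 19. Bromide 17 is coupled by Suzuki–Miyaura reaction with commercial tert-butyl (E)-3-(4,4,5,5-tetramethyl-1,3,2-dioxaborolan-2-yl)acrylate (Pd(dppf)Cl2, CsF, dioxane, 80 °C), which fixes the E geometry in the reagent and gives the tert-butyl ester of the target F6. TFA/CH2Cl2 with Et3SiH then removes the tert-butyl group to give 19.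

**Further compounds**
F1 | step 3 | (2S,3R)-1-[(tert-butyldiphenylsilyl)oxy]-2-methylhex-5-yn-3-ol | C[C@@H](CO[Si](c1ccccc1)(c1ccccc1)C(C)(C)C)[C@H](O)CC#C
F2 | step 3 | (2S,3S)-1-[(tert-butyldiphenylsilyl)oxy]-2-methylhex-5-yn-3-yl 4-nitrobenzoate | C[C@@H](CO[Si](c1ccccc1)(c1ccccc1)C(C)(C)C)[C@@H](OC(=O)c1ccc(cc1)[N+](=O)[O-])CC#C
F3 | step 5 | tert-butyl{[(2S,3S)-3-{[(E)-1,2-dichloroethenyl]oxy}-2-methylhex-5-yn-1-yl]oxy}diphenylsilane | C[C@@H](CO[Si](c1ccccc1)(c1ccccc1)C(C)(C)C)[C@@H](O/C(Cl)=C\Cl)CC#C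
F4 | step 5 | tert-butyl{[(2S,3S)-3-(ethynyloxy)-2-methylhex-5-yn-1-yl]oxy}diphenylsilane | C[C@@H](CO[Si](c1ccccc1)(c1ccccc1)C(C)(C)C)[C@@H](OC#C)CC#C
F5 | step 5 | tert-butyl{(2S)-2-[(2S)-2,3-dihydro-1-benzofuran-2-yl]propoxy}diphenylsilane | C[C@@H](CO[Si](c1ccccc1)(c1ccccc1)C(C)(C)C)[C@@H]1Cc2ccccc2O1
F6 | step 8 | tert-butyl (2E)-3-[(2S)-2-{(2S)-1-[(2E)-3-(4-hydroxyphenyl)prop-2-enoyl]oxypropan-2-yl}-2,3-dihydro-1-benzofuran-5-yl]prop-2-enoate | C[C@@H](COC(=O)/C=C/c1ccc(O)cc1)[C@@H]1Cc2cc(/C=C/C(=O)OC(C)(C)C)ccc2O1
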